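**Retrosynthetic overview**

1. The last C–C bond is C4–C(styryl) of the bicyclo[3.2.1]oct-3-ene-2,8-dione. It is made from the saturated 2,8-dione and an (E)-styrylboronate by a one-pot aerobic palladium dehydrogenation/oxidative alkenyl Heck reaction; global desilylation follows.
2. Enabling feature: C1 and C5 are bridgeheads and the C8 ketone lies between them. The C2 ketone can therefore enolise only towards C3, and hydride can leave only from C4, so the C3–C4 edge of the three-carbon bridge is the single site where the C=C and the new C–C bond can arise. Over-oxidation and aromatisation are impossible.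
3. The six-membered ring is closed at C1–C2 by an enamine-catalysed bridging aldol of a 2-(3-oxopropyl)cyclopentanone, then oxidation; the tether sets the second bridgehead.
4. The cyclopentanone triad comes from bought (R)-4-silyloxycyclopentenone: aryl conjugate addition/elimination, then a second aryl conjugate addition with enolate propargylation (all trans). The order of addition fixes which aryl group sits next to which bridgehead.
5. Ring order: five-membered ring (bought), then six-membered ring (step 6); the key step closes no ring.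

Key step: step 9

Remark: TBS = tert-butyldimethylsilyl; all six starting materials are taken as purchasable; the bicyclic compounds are numbered as bicyclo[3.2.1]octanes (C1, C5 bridgeheads; C2, C8 carbonyl carbons).

**Step 1**
Reactants: 1 5-bromobenzene-1,3-diol
Product: 2 1-bromo-3,5-bis(TBSO)benzene
Conditions: TBSCl, imidazole, DMF, rt
Reagents that add atoms: tert-butyldimethylsilyl chloride, C[Si](C)(Cl)C(C)(C)C
Why: Imidazole-promoted silylation of both phenols (silyl ether formation) should mask the acidic OH groups before the Grignard chemistry.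

**Step 2**
Reactants: 3 (4-bromophenoxy)(tert-butyl)dimethylsilane; 4 (R)-4-(TBSO)cyclopent-2-en-1-one
Product: 7 (3S,4R)-3-[4-(TBSO)phenyl]-4-(TBSO)cyclopentan-1-one (aryl trans to silyloxy), via arylmagnesium bromide 5 (not isolated), via magnesium enolate 6 (not isolated)
Conditions: Mg, THF (gives 5); CuBr·SMe2 (10 mol %), THF, −78 → −40 °C; aq NH4Cl
Reagents that add atoms: none
Why: Copper-catalysed conjugate (1,4-) addition of the aryl Grignard reagent should occur anti to the bought C4 silyloxy stereocentre (substrate control), giving the 3,4-trans ketone after protonation of the enolate.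

**Step 3**
Reactants: 7
Product: 8 (R)-4-[4-(TBSO)phenyl]cyclopent-2-en-1-one
Conditions: DBU, CH2Cl2, −20 → 0 °C
Reagents that add atoms: none
Why: E1cB β-elimination of silanolate from the β-silyloxy ketone should give the enone, and the aryl-bearing stereocentre is untouched if temperature and time are kept low.

**Step 4**
Reactants: 8; 2; 9 propargyl bromide
Product: 12 (2R,3S,4R)-3-[3,5-bis(TBSO)phenyl]-4-[4-(TBSO)phenyl]-2-(prop-2-yn-1-yl)cyclopentan-1-one (all trans), via arylmagnesium bromide 10 (not isolated), via magnesium enolate 11 (not isolated)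
Conditions: Mg, THF (gives 10); CuBr·SMe2 (10 mol %), THF, −78 °C; then 9, DMPU, −40 → 0 °C
Reagents that add atoms: none
Why: In this tandem copper-catalysed conjugate addition/enolate alkylation (three-component coupling) the second aryl group should add anti to the C4 aryl group and the regiodefined enolate should be propargylated anti to the new C3 aryl group, setting two stereocentres in one event.

**Step 5**
Reactants: 12
Product: 13 3-[(1R,2S,3R)-2-[3,5-bis(TBSO)phenyl]-3-[4-(TBSO)phenyl]-5-oxocyclopentyl]propanal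
Conditions: [CpRu(MeCN)3]PF6 (5 mol %), 5,5'-bis(trifluoromethyl)-2,2'-bipyridine (5 mol %), H2O, NMP, 25 °C
Reagents that add atoms: water, O
Why: Ruthenium-vinylidene-mediated anti-Markovnikov hydration of the terminal alkyne should give the aldehyde without touching the ketone or the aryl silyl ethers.

**Step 6**
Reactants: 13
Product: 14 (1R,5R,6S,7S)-6-[3,5-bis(TBSO)phenyl]-7-[4-(TBSO)phenyl]-2-hydroxybicyclo[3.2.1]octan-8-one (mixture of C2 carbinol epimers)
Conditions: L-proline (30 mol %), DMSO (0.02 M), rt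
Reagents that add atoms: none
Why: In this enamine-catalysed intramolecular aldol (6-enolexo bridging annulation) the enamine should form at the unsubstituted α-methylene, so the substituted α-carbon does not epimerise, and the tether forces bond formation on the face that carries the propanal chain, which sets the second bridgehead.

**Step 7**
Reactants: 14
Product: 15 (1R,5R,6S,7S)-6-[3,5-bis(TBSO)phenyl]-7-[4-(TBSO)phenyl]bicyclo[3.2.1]octane-2,8-dione
Conditions: Dess–Martin periodinane, CH2Cl2, rt
Reagents that add atoms: none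
Why: Dess–Martin oxidation should convert both carbinol epimers into the non-enolisable bridged β-diketone under neutral conditions that avoid retro-Claisen cleavage.

**Step 8**
Reactants: 16 tert-butyl(4-ethenylphenoxy)dimethylsilane; 17 vinylboronic acid pinacol ester
Product: 18 (E)-2-[4-(TBSO)phenyl]ethenylboronic acid pinacol ester
Conditions: second-generation Grubbs catalyst RuCl2(H2IMes)(PCy3)(=CHPh) (3 mol %), CH2Cl2, 40 °C
Reagents that add atoms: none
Why: Olefin cross-metathesis of the styrene with the vinylboronate should give the (E)-alkenylboronate under thermodynamic control.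

**Step 9**
Reactants: 15; 18
Product: 20 (1R,5S,6S,7S)-6-[3,5-bis(TBSO)phenyl]-7-[4-(TBSO)phenyl]-4-[(E)-2-[4-(TBSO)phenyl]ethenyl]bicyclo[3.2.1]oct-3-ene-2,8-dione, via enone 19 (not isolated)
Conditions: Pd(O2CCF3)2 (10 mol %), DMSO (20 mol %), O2 (1 atm), AcOH/EtOAc, 80 °C; then 18 (2.5 equiv), 6,6'-dimethyl-2,2'-bipyridine (12 mol %), NMP, 4 Å MS, O2 (1 atm), 50 °C
Reagents that add atoms: none
Why: Proposed new method: two known aerobic divalent-palladium processes, α,β-dehydrogenation of a cyclic ketone and the oxidative boron Heck reaction of a cyclic enone, are merged into one operation that has not been shown on a saturated ketone with an alkenylboronate. The C2 ketone of 15 should form a palladium enolate at C3, and β-hydride elimination from C4 gives enone 19 while O2 returns zerovalent palladium to divalent palladium; transmetalation of 18 then gives a styryl–palladium species that inserts across C3=C4 with the styryl group at C4, and β-hydride elimination after enolate epimerisation (or protonation followed by a second dehydrogenation) restores the enone as the dienone 20. The closest known reactions are the Pd/DMSO/O2 dehydrogenation of cyclohexanones to cyclohexenones and the aerobic oxidative Heck coupling of cyclohexenone with boronic acids. No ring is closed and no stereocentre is created, and the transient C4 centre of any conjugate-addition intermediate is erased. The selectivity needed is the site of desaturation and of C–C bond formation, and the substrate secures it: C1 and C5 are bridgeheads, so only C3 can carry the enolate and only C4 can lose hydride (Bredt's rule), the C8 ketone is inert, and the product can neither desaturate further nor aromatise. The (E)-geometry should follow from stereoretentive transmetalation of 18.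

**Step 10**
Reactants: 20
Product: 21 (1R,5S,6S,7S)-6-(3,5-dihydroxyphenyl)-7-(4-hydroxyphenyl)-4-[(E)-2-(4-hydroxyphenyl)ethenyl]bicyclo[3.2.1]oct-3-ene-2,8-dione
Conditions: HF·pyridine, pyridine, THF, 0 °C → rt, dark
Reagents that add atoms: none
Why: Fluoride cleavage of the four aryl silyl ethers under mildly acidic conditions should release the phenols without retro-Claisen cleavage of the bridged β-diketone or retro-Michael opening through a quinone methide.

**Compound list**

1 | 5-bromobenzene-1,3-diol | Oc1cc(O)cc(Br)c1 | starting material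
2 | 1-bromo-3,5-bis(TBSO)benzene | Brc1cc(O[Si](C)(C)C(C)(C)C)cc(O[Si](C)(C)C(C)(C)C)c1 | intermediate
3 | (4-bromophenoxy)(tert-butyl)dimethylsilane | Brc1ccc(O[Si](C)(C)C(C)(C)C)cc1 | starting material
4 | (R)-4-(TBSO)cyclopent-2-en-1-one | O=C1C=C[C@H](O[Si](C)(C)C(C)(C)C)C1 | starting material
5 | [4-(TBSO)phenyl]magnesium bromide | Br[Mg]c1ccc(O[Si](C)(C)C(C)(C)C)cc1 | intermediate
6 | bromomagnesium enolate of 7, (3S,4R)-3-aryl-4-(TBSO)cyclopent-1-en-1-olate | Br[Mg]OC1=C[C@@H](c2ccc(O[Si](C)(C)C(C)(C)C)cc2)[C@H](O[Si](C)(C)C(C)(C)C)C1 | intermediate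
7 | (3S,4R)-3-[4-(TBSO)phenyl]-4-(TBSO)cyclopentan-1-one | O=C1C[C@@H](c2ccc(O[Si](C)(C)C(C)(C)C)cc2)[C@H](O[Si](C)(C)C(C)(C)C)C1 | intermediate
8 | (R)-4-[4-(TBSO)phenyl]cyclopent-2-en-1-one | O=C1C[C@@H](c2ccc(O[Si](C)(C)C(C)(C)C)cc2)C=C1 | intermediate
9 | propargyl bromide | C#CCBr | starting material
10 | [3,5-bis(TBSO)phenyl]magnesium bromide | Br[Mg]c1cc(O[Si](C)(C)C(C)(C)C)cc(O[Si](C)(C)C(C)(C)C)c1 | intermediate
11 | bromomagnesium (3S,4R)-3-[3,5-bis(TBSO)phenyl]-4-[4-(TBSO)phenyl]cyclopent-1-en-1-olate | Br[Mg]OC1=C[C@@H](c2cc(O[Si](C)(C)C(C)(C)C)cc(O[Si](C)(C)C(C)(C)C)c2)[C@H](c2ccc(O[Si](C)(C)C(C)(C)C)cc2)C1 | intermediate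
12 | (2R,3S,4R)-3-[3,5-bis(TBSO)phenyl]-4-[4-(TBSO)phenyl]-2-(prop-2-yn-1-yl)cyclopentan-1-one | C#CC[C@H]1C(=O)C[C@@H](c2ccc(O[Si](C)(C)C(C)(C)C)cc2)[C@@H]1c1cc(O[Si](C)(C)C(C)(C)C)cc(O[Si](C)(C)C(C)(C)C)c1 | intermediate
13 | 3-[(1R,2S,3R)-2-[3,5-bis(TBSO)phenyl]-3-[4-(TBSO)phenyl]-5-oxocyclopentyl]propanal | O=CCC[C@H]1C(=O)C[C@@H](c2ccc(O[Si](C)(C)C(C)(C)C)cc2)[C@@H]1c1cc(O[Si](C)(C)C(C)(C)C)cc(O[Si](C)(C)C(C)(C)C)c1 | intermediate
14 | (1R,5R,6S,7S)-6-[3,5-bis(TBSO)phenyl]-7-[4-(TBSO)phenyl]-2-hydroxybicyclo[3.2.1]octan-8-one, C2 epimers | OC1CC[C@H]2C(=O)[C@@H]1[C@@H](c1ccc(O[Si](C)(C)C(C)(C)C)cc1)[C@@H]2c1cc(O[Si](C)(C)C(C)(C)C)cc(O[Si](C)(C)C(C)(C)C)c1 | intermediate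
15 | (1R,5R,6S,7S)-6-[3,5-bis(TBSO)phenyl]-7-[4-(TBSO)phenyl]bicyclo[3.2.1]octane-2,8-dione | O=C1CC[C@H]2C(=O)[C@@H]1[C@@H](c1ccc(O[Si](C)(C)C(C)(C)C)cc1)[C@@H]2c1cc(O[Si](C)(C)C(C)(C)C)cc(O[Si](C)(C)C(C)(C)C)c1 | intermediate
16 | tert-butyl(4-ethenylphenoxy)dimethylsilane | C=Cc1ccc(O[Si](C)(C)C(C)(C)C)cc1 | starting material
17 | vinylboronic acid pinacol ester | C=CB1OC(C)(C)C(C)(C)O1 | starting material
18 | (E)-2-[4-(TBSO)phenyl]ethenylboronic acid pinacol ester | CC1(C)OB(/C=C/c2ccc(O[Si](C)(C)C(C)(C)C)cc2)OC1(C)C | intermediate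
19 | (1R,5R,6S,7S)-6-[3,5-bis(TBSO)phenyl]-7-[4-(TBSO)phenyl]bicyclo[3.2.1]oct-3-ene-2,8-dione | O=C1C=C[C@H]2C(=O)[C@@H]1[C@@H](c1ccc(O[Si](C)(C)C(C)(C)C)cc1)[C@@H]2c1cc(O[Si](C)(C)C(C)(C)C)cc(O[Si](C)(C)C(C)(C)C)c1 | intermediate
20 | (1R,5S,6S,7S)-6-[3,5-bis(TBSO)phenyl]-7-[4-(TBSO)phenyl]-4-[(E)-2-[4-(TBSO)phenyl]ethenyl]bicyclo[3.2.1]oct-3-ene-2,8-dione | O=C1C=C(/C=C/c2ccc(O[Si](C)(C)C(C)(C)C)cc2)[C@H]2C(=O)[C@@H]1[C@@H](c1ccc(O[Si](C)(C)C(C)(C)C)cc1)[C@@H]2c1cc(O[Si](C)(C)C(C)(C)C)cc(O[Si](C)(C)C(C)(C)C)c1 | intermediate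
21 | (1R,5S,6S,7S)-6-(3,5-dihydroxyphenyl)-7-(4-hydroxyphenyl)-4-[(E)-2-(4-hydroxyphenyl)ethenyl]bicyclo[3.2.1]oct-3-ene-2,8-dione | O=C1C=C(/C=C/c2ccc(O)cc2)[C@H]2C(=O)[C@@H]1[C@@H](c1ccc(O)cc1)[C@@H]2c1cc(O)cc(O)c1 | target

**Step count and risks**

Total step count: 10. Longest linear sequence: 8 steps (steps 2, 3, 4, 5, 6, 7, 9, 10).

Steps most likely to fail:

1. Step 9 (Proposed new method). Dehydrogenation of the hindered ketone may be slow, so the catalyst may decay to palladium black. Oxidative homocoupling or protodeboronation of 18 may outrun insertion, or the sequence may stop at the conjugate-addition stage. Fallback with known chemistry, from 15 back to 20: 15 would be dehydrogenated with IBX (DMSO/fluorobenzene, 70 °C) to the enone 19, now isolated. A Hayashi–Miyaura conjugate addition of 18 ([Rh(cod)OH]2, dioxane/H2O, 40 °C) should then give the saturated 4-styryl diketone F1, expected from the exo face; its C4 configuration is irrelevant. A second IBX dehydrogenation, possible only along C3–C4, would return to 20.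

2. Step 3. DBU may deprotonate the γ-position of the product enone, which would racemise the aryl-bearing centre and move the double bond into conjugation with the aryl ring. Fallback from 7 back to 8: the secondary alkyl silyl ether would be cleaved selectively under acid (AcOH/THF/H2O, 45 °C; the aryl silyl ethers should survive) to the β-hydroxy ketone F2. Mesylation (MsCl, Et3N, CH2Cl2, −40 °C) would give the mesylate F3, which should eliminate in the same flask below 0 °C to 8 without a strong amidine base.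

3. Step 4. C-alkylation of the magnesium enolate may be sluggish, which allows proton transfer, loss of the regiodefined enolate, O-alkylation, or consumption of 9 by excess Grignard reagent. Fallback from 8 back to 13: after the same copper-catalysed addition of 10 to 8, the enolate 11 would be O-acylated with allyl chloroformate to the allyl enol carbonate F4. Pd(PPh3)4-catalysed decarboxylative allylation (Tsuji) should deliver the allyl group regiospecifically and anti to the neighbouring aryl group, giving the 2-allyl ketone F5. Hydroboration with disiamylborane and NaBO3 oxidation would give the primary alcohol F6, and Dess–Martin oxidation would rejoin the route at 13.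

**Further compounds**

F1 | step 9 | (1R,5R,6S,7S)-6-[3,5-bis(TBSO)phenyl]-7-[4-(TBSO)phenyl]-4-[(E)-2-[4-(TBSO)phenyl]ethenyl]bicyclo[3.2.1]octane-2,8-dione, C4 epimers | O=C1CC(/C=C/c2ccc(O[Si](C)(C)C(C)(C)C)cc2)[C@H]2C(=O)[C@@H]1[C@@H](c1ccc(O[Si](C)(C)C(C)(C)C)cc1)[C@@H]2c1cc(O[Si](C)(C)C(C)(C)C)cc(O[Si](C)(C)C(C)(C)C)c1
F2 | step 3 | (3S,4R)-3-[4-(TBSO)phenyl]-4-hydroxycyclopentan-1-one | O=C1C[C@@H](c2ccc(O[Si](C)(C)C(C)(C)C)cc2)[C@H](O)C1
F3 | step 3 | (1R,2S)-2-[4-(TBSO)phenyl]-4-oxocyclopentyl methanesulfonate | O=C1C[C@@H](c2ccc(O[Si](C)(C)C(C)(C)C)cc2)[C@H](OS(C)(=O)=O)C1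
F4 | step 4 | (3S,4R)-3-[3,5-bis(TBSO)phenyl]-4-[4-(TBSO)phenyl]cyclopent-1-en-1-yl prop-2-en-1-yl carbonate | C=CCOC(=O)OC1=C[C@@H](c2cc(O[Si](C)(C)C(C)(C)C)cc(O[Si](C)(C)C(C)(C)C)c2)[C@H](c2ccc(O[Si](C)(C)C(C)(C)C)cc2)C1
F5 | step 4 | (2R,3S,4R)-3-[3,5-bis(TBSO)phenyl]-4-[4-(TBSO)phenyl]-2-(prop-2-en-1-yl)cyclopentan-1-one | C=CC[C@H]1C(=O)C[C@@H](c2ccc(O[Si](C)(C)C(C)(C)C)cc2)[C@@H]1c1cc(O[Si](C)(C)C(C)(C)C)cc(O[Si](C)(C)C(C)(C)C)c1
F6 | step 4 | (2R,3S,4R)-3-[3,5-bis(TBSO)phenyl]-4-[4-(TBSO)phenyl]-2-(3-hydroxypropyl)cyclopentan-1-one | OCCC[C@H]1C(=O)C[C@@H](c2ccc(O[Si](C)(C)C(C)(C)C)cc2)[C@@H]1c1cc(O[Si](C)(C)C(C)(C)C)cc(O[Si](C)(C)C(C)(C)C)c1
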